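**Retrosynthetic overview**
1. Target 19 ⇐ 18: MeMgBr opens the δ-lactone joining O7 and C8 (giving 7-OH and the 3-hydroxy-3-methylbutyl chain) and cleaves both aryl esters.
2. 18 ⇐ 16: an aromatic Claisen rearrangement moves the 4'-O-prenyl group to C5' as the 1,1-dimethylallyl group.
3. 16 ⇐ 15: ring C is closed by forming the O1–C2 bond in an enantioselective anti-Markovnikov hydroetherification that also sets C3.
4. 15 ⇐ 8 + 12: Suzuki–Miyaura union of the ring A 2-bromoallyl phenol with the ring B boronate.
5. 8 ⇐ cyclohexane-1,3-dione + methyl acrylate + 2,3-dibromopropene; 12 ⇐ resorcinol monobenzoate. Ring order: ring A aromatised with its lactone first, ring B bought as an arene, ring C closed last.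

Assumption: the face selectivity of the new H-atom transfer in step 8 cannot be predicted; whichever thiol antipode gives the 3R product is used (both are equally available from BINOL).

**Step 1**
Reactants: 1 cyclohexane-1,3-dione; 2 methyl acrylate
Product: 3 methyl 3-(2,6-dioxocyclohexyl)propanoate
Conditions: NaOMe (0.1 equiv), MeOH, reflux
Reagents that add atoms: none
Why: base-catalysed Michael addition of the acidic C2 of the 1,3-dione to the acrylate; no stereocentre is formed.

**Step 2**
Reactants: 3 methyl 3-(2,6-dioxocyclohexyl)propanoate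
Product: 5 5-hydroxy-3,4-dihydro-2H-chromen-2-one, via resorcinol ester 4 (not isolated)
Conditions: 10% Pd/C, mesitylene, reflux, N2 sweep; then p-TsOH·H2O (cat.), reflux
Reagents that add atoms: none
Why: catalytic dehydrogenative aromatisation of the 2-alkylcyclohexane-1,3-dione to the 2-alkylresorcinol, then lactonisation of one phenol onto the ester, which differentiates the two hydroxyls and stores the C8 side chain.

**Step 3**
Reactants: 5 5-hydroxy-3,4-dihydro-2H-chromen-2-one; 6 2,3-dibromoprop-1-ene
Product: 7 5-[(2-bromoprop-2-en-1-yl)oxy]-3,4-dihydro-2H-chromen-2-one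
Conditions: K2CO3, dry acetone, 55 °C
Reagents that add atoms: none
Why: Williamson etherification at the allylic bromide only (the vinylic bromide is inert to SN2); the lactone survives anhydrous carbonate.

**Step 4**
Reactants: 7 5-[(2-bromoprop-2-en-1-yl)oxy]-3,4-dihydro-2H-chromen-2-one
Product: 8 6-(2-bromoprop-2-en-1-yl)-5-hydroxy-3,4-dihydro-2H-chromen-2-one
Conditions: N,N-diethylaniline, 200 °C, sealed tube, argon
Reagents that add atoms: none
Why: aromatic Claisen rearrangement ([3,3]) to the only free ortho carbon (C6), the other ortho position being the ring fusion.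

**Step 5**
Reactants: 9 3-hydroxyphenyl benzoate
Product: 10 2-bromo-5-hydroxyphenyl benzoate
Conditions: NBS (1.0 equiv), MeCN, −20 → 0 °C
Reagents that add atoms: N-bromosuccinimide, O=C1CCC(=O)N1Br
Why: electrophilic aromatic bromination directed para to the free OH, the benzoate oxygen being only a weak director.

**Step 6**
Reactants: 10 2-bromo-5-hydroxyphenyl benzoate; 11 1-bromo-3-methylbut-2-ene
Product: 12 2-bromo-5-[(3-methylbut-2-en-1-yl)oxy]phenyl benzoate
Conditions: K2CO3, acetone, 25 °C
Reagents that add atoms: none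
Why: Williamson O-prenylation (SN2 at the primary allylic bromide) at room temperature, where the benzoate does not scramble.

**Step 7**
Reactants: 12 2-bromo-5-[(3-methylbut-2-en-1-yl)oxy]phenyl benzoate; 13 bis(pinacolato)diboron; 8 6-(2-bromoprop-2-en-1-yl)-5-hydroxy-3,4-dihydro-2H-chromen-2-one
Product: 15 6-{2-[2-(benzoyloxy)-4-(3-methylbut-2-en-1-yloxy)phenyl]prop-2-en-1-yl}-5-hydroxy-3,4-dihydro-2H-chromen-2-one, via aryl pinacol boronate 14 (not isolated)
Conditions: 12, 13, PdCl2(dppf), KOAc, 1,4-dioxane, 85 °C; then 8, Pd(OAc)2/SPhos, K3PO4, H2O (10 equiv), 60 °C; work-up at pH 3–4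
Reagents that add atoms: none
Why: Miyaura borylation of the aryl bromide followed in the same pot by Suzuki–Miyaura coupling with the unhindered 1,1-disubstituted vinyl bromide; limited water and the mildly acidic work-up keep (or re-close) the lactone and spare the benzoate.

**Step 8**
Reactants: 15 6-{2-[2-(benzoyloxy)-4-(3-methylbut-2-en-1-yloxy)phenyl]prop-2-en-1-yl}-5-hydroxy-3,4-dihydro-2H-chromen-2-one
Product: 16 (3R)-3-[2-(benzoyloxy)-4-(3-methylbut-2-en-1-yloxy)phenyl]chroman in which O7 and C8 are bridged as a δ-lactone (O7–C(=O)–CH2–CH2–C8)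
Conditions: 9-mesityl-3,6-di-tert-butyl-10-phenylacridinium tetrafluoroborate (3 mol%), 2'-methoxy-3-(2,4,6-triisopropylphenyl)-1,1'-binaphthalene-2-thiol (15 mol%, the antipode that furnishes (3R)-16), 1,2-dichloroethane (0.05 M), 450 nm LEDs, −20 °C, argon
Reagents that add atoms: none
Why: Proposed new method: the excited acridinium oxidises the electron-rich α-substituted styrene of 15 to its radical cation, the ring A phenol attacks the terminal CH2 (anti-Markovnikov, 6-endo) to form the O1–C2 bond and close ring C, and after proton loss the planar tertiary benzylic C3 radical takes a hydrogen atom from the S–H of the axially chiral arenethiol on one face to set (3R) (aryl S–H of about 79 kcal/mol against a benzylic C–H of about 84 kcal/mol makes this transfer downhill and hard to reverse), after which the thiyl radical re-oxidises the acridine radical and is reprotonated; the closest known reaction types are the racemic acridinium/thiol-catalysed anti-Markovnikov hydroetherification of alkenols and enantioselective H-atom transfer from chiral thiols to prochiral carbon radicals.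

**Step 9**
Reactants: 16 (3R)-3-[2-(benzoyloxy)-4-(3-methylbut-2-en-1-yloxy)phenyl]chroman δ-lactone
Product: 18 (3R)-3-[4-acetoxy-2-(benzoyloxy)-5-(2-methylbut-3-en-2-yl)phenyl]chroman δ-lactone (same O7/C8 lactone bridge), via Claisen phenol 17 (not isolated)
Conditions: Ac2O (5 equiv), N,N-diethylaniline, 190 °C, sealed tube
Reagents that add atoms: acetic anhydride, CC(=O)OC(C)=O
Why: aromatic Claisen rearrangement of the prenyl ether delivers the inverted (1,1-dimethylallyl) group to the open C5' and not to C3', which is flanked by the benzoate; the phenol is acetylated as it forms, which blocks the abnormal Claisen pathway, and C3 is not touched.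

**Step 10**
Reactants: 18 (3R)-3-[4-acetoxy-2-(benzoyloxy)-5-(2-methylbut-3-en-2-yl)phenyl]chroman δ-lactone
Product: 19 (3R)-3-[2,4-dihydroxy-5-(2-methylbut-3-en-2-yl)phenyl]-8-(3-hydroxy-3-methylbutyl)chroman-7-ol (target)
Conditions: MeMgBr (10 equiv), THF, 0 → 25 °C; sat. aq. NH4Cl work-up (no strong acid)
Reagents that add atoms: methylmagnesium bromide, C[Mg]Br
Why: double Grignard addition to the aryl lactone gives the 7-phenol and the tertiary alcohol, and the same reagent cleaves the benzoate and acetate; the vinyl group and C3 are inert, and the neutral work-up avoids acid-driven cyclisation of the tertiary alcohol onto the 7-OH.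

**Compound list**
1 | cyclohexane-1,3-dione | O=C1CCCC(=O)C1 | starting material
2 | methyl acrylate | C=CC(=O)OC | starting material
3 | methyl 3-(2,6-dioxocyclohexyl)propanoate | COC(=O)CCC1C(=O)CCCC1=O | intermediate
4 | methyl 3-(2,6-dihydroxyphenyl)propanoate (not isolated) | COC(=O)CCc1c(O)cccc1O | intermediate
5 | 5-hydroxy-3,4-dihydro-2H-chromen-2-one | O=C1CCc2c(O)cccc2O1 | intermediate
6 | 2,3-dibromoprop-1-ene | C=C(Br)CBr | starting material
7 | 5-[(2-bromoprop-2-en-1-yl)oxy]-3,4-dihydro-2H-chromen-2-one | O=C1CCc2c(OCC(Br)=C)cccc2O1 | intermediate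
8 | 6-(2-bromoprop-2-en-1-yl)-5-hydroxy-3,4-dihydro-2H-chromen-2-one | O=C1CCc2c(O)c(CC(Br)=C)ccc2O1 | intermediate
9 | 3-hydroxyphenyl benzoate (resorcinol monobenzoate) | O=C(Oc1cccc(O)c1)c1ccccc1 | starting material
10 | 2-bromo-5-hydroxyphenyl benzoate | O=C(Oc1cc(O)ccc1Br)c1ccccc1 | intermediate
11 | 1-bromo-3-methylbut-2-ene (prenyl bromide) | CC(C)=CCBr | starting material
12 | 2-bromo-5-[(3-methylbut-2-en-1-yl)oxy]phenyl benzoate | CC(C)=CCOc1ccc(Br)c(OC(=O)c2ccccc2)c1 | intermediate
13 | bis(pinacolato)diboron | CC1(C)OB(OC1(C)C)B1OC(C)(C)C(C)(C)O1 | starting material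
14 | 5-[(3-methylbut-2-en-1-yl)oxy]-2-(4,4,5,5-tetramethyl-1,3,2-dioxaborolan-2-yl)phenyl benzoate (not isolated) | CC(C)=CCOc1ccc(B2OC(C)(C)C(C)(C)O2)c(OC(=O)c2ccccc2)c1 | intermediate
15 | 6-{2-[2-(benzoyloxy)-4-(3-methylbut-2-en-1-yloxy)phenyl]prop-2-en-1-yl}-5-hydroxy-3,4-dihydro-2H-chromen-2-one | O=C1CCc2c(O)c(CC(=C)c3ccc(OCC=C(C)C)cc3OC(=O)c3ccccc3)ccc2O1 | intermediate
16 | (3R)-3-[2-(benzoyloxy)-4-(3-methylbut-2-en-1-yloxy)phenyl]chroman with O7–C(=O)–CH2–CH2–C8 lactone bridge | O=C1CCc2c(O1)ccc1c2OC[C@H](C1)c1ccc(OCC=C(C)C)cc1OC(=O)c1ccccc1 | intermediate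
17 | (3R)-3-[2-(benzoyloxy)-4-hydroxy-5-(2-methylbut-3-en-2-yl)phenyl]chroman with the same lactone bridge (not isolated) | O=C1CCc2c(O1)ccc1c2OC[C@H](C1)c1cc(C(C)(C)C=C)c(O)cc1OC(=O)c1ccccc1 | intermediate
18 | (3R)-3-[4-acetoxy-2-(benzoyloxy)-5-(2-methylbut-3-en-2-yl)phenyl]chroman with the same lactone bridge | O=C1CCc2c(O1)ccc1c2OC[C@H](C1)c1cc(C(C)(C)C=C)c(OC(C)=O)cc1OC(=O)c1ccccc1 | intermediate
19 | (3R)-3-[2,4-dihydroxy-5-(2-methylbut-3-en-2-yl)phenyl]-8-(3-hydroxy-3-methylbutyl)chroman-7-ol (CNP0420388.1) | C=CC(C)(C)c1cc([C@@H]2COc3c(ccc(O)c3CCC(C)(C)O)C2)c(O)cc1O | target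

**Step count**
Total: 10 steps. Longest linear sequence: 8 steps (1, 2, 3, 4, 7, 8, 9, 10).

**Three steps most likely to fail**

Step 8 (the new reaction). The risks are loss of a proton from the radical cation at C4 (giving the conjugated trisubstituted alkene), attack of the benzoate carbonyl on the radical cation, thiol–ene consumption of the catalyst, and low enantioselectivity. The thiol is not commercial and is made separately from BINOL. The ee is measured by chiral HPLC and raised by crystallisation of 16 or 18 if needed.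
Fallback (known chemistry), from 15 back to 16: a copper-catalysed enantioselective protoboration of the 1,1-disubstituted alkene (CuCl, DTBM-SEGPHOS of the antipode that gives the required sense, NaOtBu cat., 13, MeOH, THF, 0 °C) puts boron on the terminal carbon and gives the primary pinacol boronate F1. Oxidation with NaBO3·4H2O in THF/H2O gives the primary alcohol F2. An intramolecular Mitsunobu etherification (PPh3, DIAD, THF, 0 °C) of the ring A phenol onto the CH2OH then closes ring C to 16 without touching the stereocentre; the 2'-benzoate blocks the competing five-ring closure.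

Step 9 (Claisen rearrangement of the prenyl ether). The risks are partial migration to C3', loss of the prenyl group as isoprene, and abnormal Claisen products if acetylation is slow.
Fallback, from 16 back to 17: TiCl4/n-Bu4NI (CH2Cl2, −78 °C) removes the prenyl group and gives the 4'-phenol F3. NBS (MeCN, −20 °C) brominates ortho to the new hydroxyl at the open C5' and gives the bromophenol F4. A branched-selective (γ) palladium-catalysed Suzuki–Miyaura coupling with prenyl pinacol boronate (Pd(OAc)2, dialkylbiarylphosphine ligand, K3PO4, THF/H2O, 40 °C) then places the 1,1-dimethylallyl group on the carbon that carried bromine and gives 17, which is acetylated (Ac2O, pyridine) to 18.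

Step 7 (one-pot borylation and Suzuki–Miyaura coupling). The risks are acyl transfer or hydrolysis of the benzoate and lactone under base, protodeboronation of the ortho-acyloxy boronate 14, and ionisation of the prenyl ether by zerovalent palladium.
Fallback, from 8 and 12 directly to 15: a nickel-catalysed reductive cross-electrophile coupling of the vinyl bromide with the aryl bromide (NiBr2(dme), 4,4'-di-tert-butyl-2,2'-bipyridine, Zn dust, DMA, 40 °C), which needs neither a boronate nor a base and makes no new compound.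

**Further compounds**
F1 | step 8 | 6-{(2R)-2-[2-(benzoyloxy)-4-(3-methylbut-2-en-1-yloxy)phenyl]-3-(4,4,5,5-tetramethyl-1,3,2-dioxaborolan-2-yl)propyl}-5-hydroxy-3,4-dihydro-2H-chromen-2-one | O=C1CCc2c(O)c(C[C@@H](CB3OC(C)(C)C(C)(C)O3)c3ccc(OCC=C(C)C)cc3OC(=O)c3ccccc3)ccc2O1
F2 | step 8 | 6-{(2R)-2-[2-(benzoyloxy)-4-(3-methylbut-2-en-1-yloxy)phenyl]-3-hydroxypropyl}-5-hydroxy-3,4-dihydro-2H-chromen-2-one | O=C1CCc2c(O)c(C[C@@H](CO)c3ccc(OCC=C(C)C)cc3OC(=O)c3ccccc3)ccc2O1
F3 | step 9 | (3R)-3-[2-(benzoyloxy)-4-hydroxyphenyl]chroman with O7–C(=O)–CH2–CH2–C8 lactone bridge | O=C1CCc2c(O1)ccc1c2OC[C@H](C1)c1ccc(O)cc1OC(=O)c1ccccc1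
F4 | step 9 | (3R)-3-[2-(benzoyloxy)-5-bromo-4-hydroxyphenyl]chroman with O7–C(=O)–CH2–CH2–C8 lactone bridge | O=C1CCc2c(O1)ccc1c2OC[C@H](C1)c1cc(Br)c(O)cc1OC(=O)c1ccccc1
F0 | step 7 | none | none
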